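**Retrosynthetic overview**

1. Target ⇐ desilylation and tert-butyl ester acidolysis ⇐ double caffeoylation at O1 and O3 of a tert-butyl quinate whose O4/O5 are bridged by a disiloxane ⇐ equatorial hydride addition to the corresponding 3-ketone (a 3-dehydroquinate).
2. Enabling feature: in the cyclohexane ring C1–C6, C1 (tertiary carbinol bearing the carboxyl) and C3 (oxygenated) are 1,3-related through the C2 methylene, so at the C3-ketone level C1–C2–C3 is an aldol retron. Both carry oxygen, so one oxygen can bridge them: the carbocycle is the carba-isomer of a pyran ring (O, C1, C6, C5, C4, C3) bearing C2 as an exocyclic methylene on C3.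
3. Key disconnection C1–C2: mercury-triggered oxygen-to-carbon ring transposition (Ferrier-type hydrolysis, then 6-enolexo aldol) of a cyclic bis-enol ether. It sets the quaternary C1; C4 and C5 come unchanged from C4 and C3 of D-glucal.
4. Bis-enol ether ⇐ C1-lithiation and carboxylation ⇐ 5,6-elimination ⇐ 6-O-tosyl-3,4-O-disiloxane-D-glucal ⇐ D-glucal.
5. Ring order: the pyran ring is bought with D-glucal and is given up when the only ring of the core, the cyclohexane, forms in the key step; the temporary seven-membered disiloxane ring (step 2) is removed last.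

Key step: step 5

Remark on the chemistry: the quinic acid ring is numbered C1 (carboxyl-bearing carbon) to C6, with C3 the carbon carrying the secondary caffeate; sugar-derived intermediates keep carbohydrate numbering. TIPDS = 1,1,3,3-tetraisopropyldisiloxane-1,3-diyl, TBS = tert-butyldimethylsilyl.

**Route**

Step 1
Reactants: 1 D-glucal
Product: 2 6-O-(p-tolylsulfonyl)-D-glucal
Conditions: TsCl (1.1 equiv), pyridine, −20 °C → 0 °C
Reagents that add atoms: p-toluenesulfonyl chloride, Cc1ccc(cc1)S(Cl)(=O)=O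
Why: Sulfonylation of the primary 6-OH is much faster than that of the two secondary hydroxyls (steric control) under basic conditions that leave the enol ether untouched, giving a known type of 6-O-sulfonyl glycal.

Step 2
Reactants: 2 6-O-(p-tolylsulfonyl)-D-glucal
Product: 3 6-O-(p-tolylsulfonyl)-3,4-O-TIPDS-D-glucal
Conditions: (i-Pr2SiCl)2O (1.1 equiv), pyridine, 0 °C → rt
Reagents that add atoms: 1,3-dichloro-1,1,3,3-tetraisopropyldisiloxane, CC(C)[Si](Cl)(C(C)C)O[Si](Cl)(C(C)C)C(C)C
Why: The bifunctional silyl dichloride bridges the only remaining diol, the trans-diequatorial 3,4-diol, as a seven-membered cyclic disiloxane (silyl ether formation) that tolerates t-BuLi, the mercury salt and hydride and later holds O4/O5 diequatorial in the chair transition state.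

Step 3
Reactants: 3 6-O-(p-tolylsulfonyl)-3,4-O-TIPDS-D-glucal
Product: 5 1,5-anhydro-2,6-dideoxy-3,4-O-TIPDS-D-threo-hexa-1,5-dienitol, via 6-iodide 4 (not isolated)
Conditions: NaI, DBU, n-Bu4NI (cat.), 4 Å MS, DMSO, 80 °C
Reagents that add atoms: none
Why: Finkelstein exchange of the primary tosylate to the iodide and DBU-mediated E2 loss of HI across C5–C6 is the standard entry to 6-deoxyhex-5-enopyranose enol ethers; the C5 stereocenter is deliberately erased while C3 and C4 are untouched.

Step 4
Reactants: 5 1,5-anhydro-2,6-dideoxy-3,4-O-TIPDS-D-threo-hexa-1,5-dienitol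
Product: 7 tert-butyl 2,6-anhydro-3,7-dideoxy-4,5-O-TIPDS-D-threo-hepta-2,6-dienonate, via 1-lithio glycal 6 (not isolated)
Conditions: t-BuLi (2.5 equiv), THF, −78 → 0 °C; then Boc2O (3 equiv), −78 °C → rt; H2O quench
Reagents that add atoms: di-tert-butyl dicarbonate (Boc2O), CC(C)(C)OC(=O)OC(=O)OC(C)(C)C
Why: Kinetic deprotonation of the alpha-alkoxyvinyl C1–H of silyl-protected glycals with t-BuLi is well precedented (the exocyclic methylene hydrogens are beta to oxygen and much less acidic) and the vinyllithium is acylated by Boc2O to the acid-cleavable tert-butyl ester.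

Step 5
Reactants: 7 tert-butyl 2,6-anhydro-3,7-dideoxy-4,5-O-TIPDS-D-threo-hepta-2,6-dienonate
Product: 9 tert-butyl 3-dehydro-4,5-O-TIPDS-quinate (1-OH axial and cis to O4; O4/O5 trans-diequatorial), via ring-opened mercurio diketo ester 8 (not isolated)
Conditions: Hg(OCOCF3)2 (10 mol %), acetone/H2O (4:1), 0 °C → rt
Reagents that add atoms: water, O
Why: Proposed new method: Hg(OCOCF3)2 (divalent mercury) adds at the terminal carbon of the electron-rich exocyclic enol ether (the ring C=C is a deactivated push-pull 2-alkoxyacrylate), water traps the oxocarbenium ion, and the hemiketal collapses with cleavage of the ring C–O bond so that the ring oxygen leaves as the enol of the alpha-keto ester, which tautomerizes to the C1 ketone of 8, whose alpha-mercurio ketone then adds through C2 to that ketone and releases the mercury salt for turnover. The closest known reaction type is the Ferrier carbocyclization of 6-deoxyhex-5-enopyranosides (and, biomimetically, the aldol closure of the ring-opened 3-deoxyheptulosonate to 3-dehydroquinate); new here is that the acceptor carbonyl is a ketone uncovered from a glycal-type enol ether instead of an aldehyde from an anomeric acetal. The cyclohexane, the only ring formed, is closed by a 6-(enolexo)-exo-trig aldol addition. The new stereocenter C1 is controlled by the substrate: in the chair transition state the disiloxane-bridged O4 and O5 are diequatorial, the bulky CO2t-Bu group takes the equatorial and the carbonyl oxygen the axial position, so that 1-OH ends up axial, trans to O5 and cis to O4, the sense seen in Ferrier carbocyclizations (new hydroxyl trans to the oxygen on the second carbon away). The step needs chemoselective mercuration of the exocyclic over the endocyclic alkene (secured by the ester conjugation of the latter), an enolate located only at C2 (secured by the position of mercury, so that C4 cannot epimerize and O5 cannot be beta-eliminated), and survival of the beta-hydroxy ketone (near-neutral medium at room temperature, no dehydration towards the 3-dehydroshikimate).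

Step 6
Reactants: 9 tert-butyl 3-dehydro-4,5-O-TIPDS-quinate
Product: 10 tert-butyl 4,5-O-TIPDS-quinate (1-OH and 3-OH free and cis-diaxial)
Conditions: Li[HB(s-Bu)3] (2.5 equiv), THF, −78 °C; then AcOH, −78 °C → rt
Reagents that add atoms: none
Why: The bulky trialkylborohydride attacks the cyclohexanone from the equatorial direction (the axial trajectory is additionally blocked by the axial O1, 1,3 to the carbonyl carbon), so the new 3-OH is axial, cis to O1 and O4 as in quinic acid (substrate-controlled diastereoselective ketone reduction); the cold acetic acid quench limits retro-aldol opening and silyl migration.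

Step 7
Reactants: 11 caffeic acid
Product: 13 (E)-3-[3,4-bis(tert-butyldimethylsilyloxy)phenyl]acrylic acid, via silyl ester 12 (not isolated)
Conditions: TBSCl (3.5 equiv), imidazole, DMF, rt; then AcOH/THF/H2O, rt
Reagents that add atoms: tert-butyldimethylsilyl chloride (TBSCl), CC(C)(C)[Si](C)(C)Cl
Why: Exhaustive silylation of both phenols and the carboxyl group followed by selective hydrolysis of the labile silyl ester in mild aqueous acid is a standard way to the bis-silyl-protected cinnamic acid; the E-alkene is untouched.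

Step 8
Reactants: 13 (E)-3-[3,4-bis(tert-butyldimethylsilyloxy)phenyl]acrylic acid
Product: 14 (E)-3-[3,4-bis(tert-butyldimethylsilyloxy)phenyl]acryloyl chloride
Conditions: (COCl)2, DMF (cat.), CH2Cl2, 0 °C → rt; used crude
Reagents that add atoms: oxalyl chloride, ClC(=O)C(=O)Cl
Why: Oxalyl chloride with catalytic DMF (Vilsmeier-type activation) converts the acid into the acid chloride under conditions that aryl silyl ethers and the E-alkene survive.

Step 9
Reactants: 10 tert-butyl 4,5-O-TIPDS-quinate; 14 (E)-3-[3,4-bis(tert-butyldimethylsilyloxy)phenyl]acryloyl chloride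
Product: 15 tert-butyl 1,3-bis-O-[(E)-3,4-bis(tert-butyldimethylsilyloxy)cinnamoyl]-4,5-O-TIPDS-quinate
Conditions: 14 (4 equiv), DMAP, pyridine/ClCH2CH2Cl, 50 °C
Reagents that add atoms: none
Why: DMAP-catalysed acyl transfer from an excess of the acid chloride (N-acylpyridinium, Steglich-type acylation) esterifies the secondary axial 3-OH and then the tertiary 1-OH, while O4 and O5 stay masked by the disiloxane so that no regiochemical question arises.

Step 10
Reactants: 15 tert-butyl 1,3-bis-O-[(E)-3,4-bis(tert-butyldimethylsilyloxy)cinnamoyl]-4,5-O-TIPDS-quinate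
Product: 16 1,3-bis-O-[(E)-3,4-bis(tert-butyldimethylsilyloxy)cinnamoyl]-4,5-O-TIPDS-quinic acid
Conditions: TFA/CH2Cl2 (1:4), 0 °C → rt
Reagents that add atoms: none
Why: Acidolysis of the tert-butyl ester with TFA (alkyl–oxygen cleavage with loss of isobutene) frees the carboxylic acid while aryl silyl ethers, the disiloxane and the two cinnamate esters persist, the tertiary C1–O acyl bond being protected from ionization by the neighbouring carboxyl.

Step 11
Reactants: 16 1,3-bis-O-[(E)-3,4-bis(tert-butyldimethylsilyloxy)cinnamoyl]-4,5-O-TIPDS-quinic acid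
Product: 17 1,3-di-O-caffeoylquinic acid
Conditions: HF·pyridine, THF/pyridine, 0 °C → rt
Reagents that add atoms: none
Why: Fluoride cleaves all Si–O bonds (cyclic disiloxane and four aryl silyl ethers) under acidic, non-basic conditions, which avoids the base-induced acyl migration and ester cleavage to which caffeoylquinic acids are prone.

**Compound list**

1 | D-glucal (1,5-anhydro-2-deoxy-D-arabino-hex-1-enitol) | OC[C@H]1OC=C[C@@H](O)[C@@H]1O | starting material
2 | 6-O-(p-tolylsulfonyl)-D-glucal | Cc1ccc(cc1)S(=O)(=O)OC[C@H]1OC=C[C@@H](O)[C@@H]1O | intermediate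
3 | 6-O-(p-tolylsulfonyl)-3,4-O-TIPDS-D-glucal | Cc1ccc(cc1)S(=O)(=O)OC[C@H]1OC=C[C@@H](O[Si](C(C)C)(C(C)C)O[Si](C(C)C)(C(C)C)O2)[C@@H]12 | intermediate
4 | 6-deoxy-6-iodo-3,4-O-TIPDS-D-glucal | IC[C@H]1OC=C[C@@H](O[Si](C(C)C)(C(C)C)O[Si](C(C)C)(C(C)C)O2)[C@@H]12 | intermediate
5 | 1,5-anhydro-2,6-dideoxy-3,4-O-TIPDS-D-threo-hexa-1,5-dienitol | C=C1OC=C[C@@H](O[Si](C(C)C)(C(C)C)O[Si](C(C)C)(C(C)C)O2)[C@@H]12 | intermediate
6 | 1-lithio derivative of 5 | C=C1OC([Li])=C[C@@H](O[Si](C(C)C)(C(C)C)O[Si](C(C)C)(C(C)C)O2)[C@@H]12 | intermediate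
7 | tert-butyl 2,6-anhydro-3,7-dideoxy-4,5-O-TIPDS-D-threo-hepta-2,6-dienonate | C=C1OC(C(=O)OC(C)(C)C)=C[C@@H](O[Si](C(C)C)(C(C)C)O[Si](C(C)C)(C(C)C)O2)[C@@H]12 | intermediate
8 | tert-butyl 3,7-dideoxy-4,5-O-TIPDS-7-(trifluoroacetoxymercurio)-D-threo-hepto-2,6-diulosonate | CC(C)(C)OC(=O)C(=O)C[C@@H](O[Si](C(C)C)(C(C)C)O[Si](C(C)C)(C(C)C)O1)[C@H]1C(=O)C[Hg]OC(=O)C(F)(F)F | intermediate
9 | tert-butyl 3-dehydro-4,5-O-TIPDS-quinate | O=C1C[C@@](O)(C(=O)OC(C)(C)C)C[C@@H](O[Si](C(C)C)(C(C)C)O[Si](C(C)C)(C(C)C)O2)[C@@H]12 | intermediate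
10 | tert-butyl 4,5-O-TIPDS-quinate | O[C@@H]1C[C@@](O)(C(=O)OC(C)(C)C)C[C@@H](O[Si](C(C)C)(C(C)C)O[Si](C(C)C)(C(C)C)O2)[C@@H]12 | intermediate
11 | caffeic acid ((E)-3-(3,4-dihydroxyphenyl)acrylic acid) | OC(=O)/C=C/c1ccc(O)c(O)c1 | starting material
12 | tert-butyldimethylsilyl (E)-3-[3,4-bis(tert-butyldimethylsilyloxy)phenyl]acrylate | CC(C)(C)[Si](C)(C)OC(=O)/C=C/c1ccc(O[Si](C)(C)C(C)(C)C)c(O[Si](C)(C)C(C)(C)C)c1 | intermediate
13 | (E)-3-[3,4-bis(tert-butyldimethylsilyloxy)phenyl]acrylic acid | OC(=O)/C=C/c1ccc(O[Si](C)(C)C(C)(C)C)c(O[Si](C)(C)C(C)(C)C)c1 | intermediate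
14 | (E)-3-[3,4-bis(tert-butyldimethylsilyloxy)phenyl]acryloyl chloride | ClC(=O)/C=C/c1ccc(O[Si](C)(C)C(C)(C)C)c(O[Si](C)(C)C(C)(C)C)c1 | intermediate
15 | tert-butyl 1,3-bis-O-[(E)-3,4-bis(tert-butyldimethylsilyloxy)cinnamoyl]-4,5-O-TIPDS-quinate | O=C(/C=C/c1ccc(O[Si](C)(C)C(C)(C)C)c(O[Si](C)(C)C(C)(C)C)c1)O[C@@H]1C[C@@](OC(=O)/C=C/c3ccc(O[Si](C)(C)C(C)(C)C)c(O[Si](C)(C)C(C)(C)C)c3)(C(=O)OC(C)(C)C)C[C@@H](O[Si](C(C)C)(C(C)C)O[Si](C(C)C)(C(C)C)O2)[C@@H]12 | intermediate
16 | 1,3-bis-O-[(E)-3,4-bis(tert-butyldimethylsilyloxy)cinnamoyl]-4,5-O-TIPDS-quinic acid | O=C(/C=C/c1ccc(O[Si](C)(C)C(C)(C)C)c(O[Si](C)(C)C(C)(C)C)c1)O[C@@H]1C[C@@](OC(=O)/C=C/c3ccc(O[Si](C)(C)C(C)(C)C)c(O[Si](C)(C)C(C)(C)C)c3)(C(=O)O)C[C@@H](O[Si](C(C)C)(C(C)C)O[Si](C(C)C)(C(C)C)O2)[C@@H]12 | intermediate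
17 | 1,3-di-O-caffeoylquinic acid | O=C(/C=C/c1ccc(O)c(O)c1)O[C@@H]1C[C@@](OC(=O)/C=C/c2ccc(O)c(O)c2)(C(=O)O)C[C@@H](O)[C@@H]1O | target

**Step count and risks**

Total step count: 11. Longest linear sequence: 9 steps (steps 1–6 and 9–11).

Steps most likely to fail:

Step 5 (Proposed new method). The cascade may stall after ring opening (protodemercuration to the acyclic diketone without carbon–carbon bond formation), or mercuration may be unselective between the two enol ethers. Fallback with known chemistry, from 7 back to 9: hydrolysis of both enol ethers of 7 with dilute acid (pyridinium p-toluenesulfonate cat., acetone/H2O, rt) would give the acyclic tert-butyl 3,7-dideoxy-4,5-O-TIPDS-D-threo-hepto-2,6-diulosonate F1. An amine-catalysed intramolecular aldol addition (L-proline, DMSO, rt; enamine of the methyl ketone, 6-enolexo closure onto the alpha-keto ester) should then close the ring to 9.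

Step 9. Acylation may stop after esterification of 3-OH, because the tertiary axial 1-OH is shielded by the 1,3-diaxial ester, and prolonged heating invites acyl scrambling. Fallback from 10 back to 15: the cinnamoyl units are built on the alcohol instead of being transferred. Heating 10 with Meldrum's acid (toluene, 90 °C) should open this small acyl donor at both hydroxyls to give tert-butyl 1,3-bis-O-(carboxyacetyl)-4,5-O-TIPDS-quinate F2. Knoevenagel–Doebner condensation of F2 with 3,4-bis(tert-butyldimethylsilyloxy)benzaldehyde F3 (from 3,4-dihydroxybenzaldehyde with TBSCl, imidazole, DMF) in pyridine with piperidine (cat.) at 40 °C would form both E-alkenes with loss of CO2 and give 15.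

Step 4. Metalation of the acid-labile bis-enol ether 5 may be unselective (competing allylic deprotonation or attack on the disiloxane), and C-acylation may be incomplete. Fallback from 1 back to 7: the order is reversed so that the carboxyl is introduced on a fully silylated glucal, a directly precedented substrate class, and the exocyclic alkene is made last. Selective silylation of 1 (TBSCl, imidazole, DMF, 0 °C) gives 6-O-(tert-butyldimethylsilyl)-D-glucal F4. Disiloxane bridging as in step 2 gives 6-O-(tert-butyldimethylsilyl)-3,4-O-TIPDS-D-glucal F5. Treatment with t-BuLi then Boc2O as in step 4 gives tert-butyl 2,6-anhydro-7-O-(tert-butyldimethylsilyl)-3-deoxy-4,5-O-TIPDS-D-arabino-hept-2-enonate F6. Selective cleavage of the primary silyl ether (camphorsulfonic acid cat., MeOH/CH2Cl2, 0 °C) gives tert-butyl 2,6-anhydro-3-deoxy-4,5-O-TIPDS-D-arabino-hept-2-enonate F7. Iodination (I2, PPh3, imidazole, toluene, rt) gives tert-butyl 2,6-anhydro-3,7-dideoxy-7-iodo-4,5-O-TIPDS-D-arabino-hept-2-enonate F8, and E2 elimination with DBU (THF, 60 °C) gives 7.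

Further compounds

F1 | step 5 | tert-butyl 3,7-dideoxy-4,5-O-TIPDS-D-threo-hepto-2,6-diulosonate | CC(C)(C)OC(=O)C(=O)C[C@@H](O[Si](C(C)C)(C(C)C)O[Si](C(C)C)(C(C)C)O1)[C@H]1C(C)=O
F2 | step 9 | tert-butyl 1,3-bis-O-(carboxyacetyl)-4,5-O-TIPDS-quinate | OC(=O)CC(=O)O[C@@H]1C[C@@](OC(=O)CC(=O)O)(C(=O)OC(C)(C)C)C[C@@H](O[Si](C(C)C)(C(C)C)O[Si](C(C)C)(C(C)C)O2)[C@@H]12
F3 | step 9 | 3,4-bis(tert-butyldimethylsilyloxy)benzaldehyde | O=Cc1ccc(O[Si](C)(C)C(C)(C)C)c(O[Si](C)(C)C(C)(C)C)c1
F4 | step 4 | 6-O-(tert-butyldimethylsilyl)-D-glucal | CC(C)(C)[Si](C)(C)OC[C@H]1OC=C[C@@H](O)[C@@H]1O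
F5 | step 4 | 6-O-(tert-butyldimethylsilyl)-3,4-O-TIPDS-D-glucal | CC(C)(C)[Si](C)(C)OC[C@H]1OC=C[C@@H](O[Si](C(C)C)(C(C)C)O[Si](C(C)C)(C(C)C)O2)[C@@H]12
F6 | step 4 | tert-butyl 2,6-anhydro-7-O-(tert-butyldimethylsilyl)-3-deoxy-4,5-O-TIPDS-D-arabino-hept-2-enonate | CC(C)(C)[Si](C)(C)OC[C@H]1OC(C(=O)OC(C)(C)C)=C[C@@H](O[Si](C(C)C)(C(C)C)O[Si](C(C)C)(C(C)C)O2)[C@@H]12
F7 | step 4 | tert-butyl 2,6-anhydro-3-deoxy-4,5-O-TIPDS-D-arabino-hept-2-enonate | OC[C@H]1OC(C(=O)OC(C)(C)C)=C[C@@H](O[Si](C(C)C)(C(C)C)O[Si](C(C)C)(C(C)C)O2)[C@@H]12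
F8 | step 4 | tert-butyl 2,6-anhydro-3,7-dideoxy-7-iodo-4,5-O-TIPDS-D-arabino-hept-2-enonate | IC[C@H]1OC(C(=O)OC(C)(C)C)=C[C@@H](O[Si](C(C)C)(C(C)C)O[Si](C(C)C)(C(C)C)O2)[C@@H]12
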